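## Structural features

The target is a pentacyclic bis-lactone; atoms are labelled here by phthalide numbering for the butenolide half (C1, O2, C3, C3a, C4–C7, C7a), with C3' for the spiro carbon and C8' for the propyl-bearing carbon. Ring A is an α,β-unsaturated γ-lactone (C1, O2, C3, C3a, C7a) with a (Z)-butylidene group on C3, and it is fused through the tetrasubstituted C3a=C7a bond to ring B, a cyclohexene (C3a, C4, C5, C6, C7, C7a). Ring C is a cyclobutane (C6, C7, C3', C8') cis-fused to ring B at C6–C7, and C3' is also the spiro carbon of a phthalide (lactone ring D on benzene ring E). The four stereocentres C6 (S), C7 (R), C3' (R) and C8' (R) are contiguous on ring C: the hydrogens at C6, C7, C8' and the aryl carbon lie on the convex face, while ring B, the propyl group and the ring D oxygen share the concave face. The fragile parts are the cross-conjugated (Z)-alkylidene butenolide (light, acid, base, oxygen, E/Z drift), the γ-acidic butenolide, and any cyclobutanone intermediate with an enolisable C8'. The real difficulty is the quaternary spiro centre between two tertiary centres, together with a propyl group that must sit on the crowded concave face against the thermodynamic preference. The key step uses the fact that C3', at the ketone oxidation level, is bonded to C7, which is allylic to C3a=C7a; ring C is then a β,γ-unsaturated cyclobutanone and the 1,3-acyl-shift isomer of a bicyclo[2.2.2]oct-5-en-2-one in which C3' is bonded to C3a.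

## Logic of the disconnections

**24 ⇒ 20 + 7 (through 23, 22, 21).** The exocyclic C3=C8 double bond and behind it the C3–C8 bond are cut. C3 is the γ-carbon of ring A and becomes the nucleophilic 5-position of a 2-silyloxyfuran in 21, so the four-carbon chain can come from 7. This takes the light- and base-sensitive dienyl lactone and its alkene geometry out of every earlier intermediate. The forward steps must react at C3 only and must eliminate to the Z isomer.

**20 ⇒ 16 + 17 (through 19, 18).** The C3'–aryl bond and the C3'–O bond of ring D are cut, leaving ketone 16 and the ortho-metalated benzoate 18 made from 17. The cut is placed here because the C3' carbonyl is needed for the key step and because a cyclobutanone is much more electrophilic than the ring A lactone. Two rings and the quaternary centre disappear at once. The nucleophile must enter from the convex face and must add faster than it deprotonates C3 or C8'.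

**16 ⇒ 15.** The C3'–C7 bond is cut, C3' is reconnected to C3a, and the double bond moves from C3a=C7a to C7a=C7. This is the retron of a photochemical 1,3-acyl shift. The strained cis-fused cyclobutanone becomes a bicyclo[2.2.2]octenone, whose three stereocentres are those of a Diels–Alder adduct. The forward step must follow the singlet 1,3-shift and not the triplet oxa-di-π-methane path, and C8' must not epimerise on the way.

**15 ⇒ 14 ⇒ 12 ⇒ 6 + 11 (through 13).** 15 is the resolved enantiomer of 14, and the C3' carbonyl of 14 is traced to the C–NO2 group of 12. The C3'–C3a and C8'–C6 bonds are then cut in the retro-Diels–Alder sense, with 11 as a propylketene equivalent. The bicycle falls apart into a flat diene and a five-carbon dienophile; the E geometry of 11 and an endo nitro group fix the propyl group anti to the alkene bridge. The forward cycloaddition must bond the β-carbon of 11 to C6 (not C3a) and must place the nitro group endo. The ketone has to be unmasked without enolising C8', because the propyl epimer needed is probably the less stable one.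

**11 ⇒ 7 + 8 (through 10, 9).** The C=C bond of 11 is cut by a nitroaldol and dehydration, which gives the E isomer under thermodynamic control. 7 is used twice in the route.

**6 ⇒ 5 ⇒ 3 + 4 ⇒ 1 + 2.** The C6=C7 bond is cut by ring-closing metathesis, the C7a–C7 bond by a vinyl cross-coupling and the C3a–C4 bond by an alkyl cross-coupling on the dibromide 1. This fixes the position of the second double bond of 6 by construction. A dehydrogenation of the tetrahydrophthalide would have to choose between several allylic positions and could run on to the aromatic phthalide. The couplings must take the two C–Br bonds of 1 in the right order (C4 before C3).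

## Other disconnections considered

**Alternative 1:** The cut is through ring B at C5–C6 and C7–C7a. Cyclobut-2-enone A1 and (E)-1-(tert-butyldimethylsilyloxy)buta-1,3-diene A2 would combine in an endo Diels–Alder reaction under a chiral Lewis acid to give the silyloxy cis-bicyclo[4.2.0]octenone A3.
- In its favour: the strained enone is a very reactive dienophile, the regiochemistry follows the ortho rule, and the absolute configuration of C6 and C7 would come from a catalyst. On absolute stereocontrol and on the ease of the cycloaddition this is better than the chosen plan, which needs a resolution and a sluggish thermal cycloaddition.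
- Against it: A3 has no propyl group and none of the carbons C1 and C3. Alkylation of its enolate would put the propyl group on the convex face, the wrong one. Its C7a oxygen is β to the cyclobutanone, so elimination and ring opening threaten. Ring A would have to be annulated with a shift of the double bond from C3a=C4 to C3a=C7a.
- Comparison: both plans rely on convex-face attack for the spiro centre (equal). The mechanism is a thermal, scalable [4+2] against a photostationary photoreaction (better). Step economy after the key step is clearly worse.

**Alternative 2:** The cut is at the spiro centre: C3'–aryl, aryl–C(imidoyl) and C(imidoyl)–O. The aryne from 2-(trimethylsilyl)phenyl triflate A5, tert-butyl isocyanide A6 and endo-8-propylbicyclo[4.2.0]oct-2-en-7-one A4 would give the spiro iminolactone A7.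
- In its favour: the conditions are neutral and fluoride-triggered, so the enolisable cyclobutanone and an acidic butenolide are better tolerated than with a Grignard reagent (equal or better than step 10). A4 is one ketene–diene [2+2] step from simple materials and has the endo propyl group by the nature of that reaction, which is shorter than the chosen access to the cyclobutanone.
- Against it: the ketene cycloaddition leaves the ring B alkene at C4=C5 and makes C3a and C7a plain methylene groups, so the whole of ring A would have to be built at unactivated positions with little regiochemical guidance. The imidate needs a separate hydrolysis, and ketones are weaker partners than aldehydes in this coupling.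
- Comparison: A4 is racemic, so a resolution is needed as in the chosen plan (equal). The spiro-annulation itself is kept here as the fallback for step 10.

**Alternative 3:** The cut is at C8'–C3' and C6–C7. Semihydrogenation of the enyne A8 would give the tetraene A9, which should close by 8π conrotation and then 6π disrotation to the 4,5-didehydro tetracycle A10.
- Correction to the geometry: the conrotation needs the propyl group and the aryl carbon as the two outward groups. By the CIP rules the C7=C3' double bond is then Z (ring D oxygen cis to C7a), so A9 is (E,Z,Z,Z) and only its carbon chain runs E,Z,Z,E. This is the usual stable geometry of 3-ylidenephthalides.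
- In its favour: rings B and C and three stereocentres form in one thermal operation with rings A, D and E already in place. The assembly is convergent and needs no photochemistry (better on convergence).
- Against it: the conrotation fixes only the C8'/C3' relationship. Which pair ends up on the concave face is decided in the 6π step, where nothing in A9 clearly favours the crowded arrangement needed. The fully substituted terminus C3' should slow the 8π closure. C4=C5 must afterwards be reduced selectively within a conjugated dienyl lactone.
- Comparison: A10 is racemic and still lacks the butylidene group, so the resolution and the endgame are the same as in the chosen plan (equal). The step count is similar, but the stereochemical risk is concentrated in one step that cannot be corrected.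

Key step: step 9

**Remarks on the chemistry.**
- The SMILES strings of the key-step precursor and product were checked against the target. They are consistent: the propyl group anti to the alkene bridge in 15 becomes the concave-face propyl group of 16.
- 12, 13 and 14 are racemates; their SMILES show the enantiomer that is carried forward.
- The absolute configuration of 15 is to be assigned after the resolution, for example by vibrational circular dichroism.

## Route

Step 1
Reactants: 1 3,4-dibromofuran-2(5H)-one; 2 but-3-en-1-ylboronic acid
Product: 3 3-bromo-4-(but-3-en-1-yl)furan-2(5H)-one
Conditions: PdCl2(MeCN)2 (5 mol %), AsPh3 (20 mol %), Ag2O (3 equiv), THF, 65 °C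
Reagents that add atoms: none
Why: Suzuki–Miyaura coupling; zerovalent palladium inserts faster into the C4–Br bond (β-position of the enoate, a vinylogous acyl bromide) than into C3–Br, as is general for 3,4-dihalobutenolides, and Ag2O drives transmetalation of the alkylboronic acid without an aqueous base that would attack the lactone.

Step 2
Reactants: 3 3-bromo-4-(but-3-en-1-yl)furan-2(5H)-one; 4 tributyl(ethenyl)stannane
Product: 5 4-(but-3-en-1-yl)-3-ethenylfuran-2(5H)-one
Conditions: Pd2(dba)3 (2.5 mol %), AsPh3 (20 mol %), NMP, 60 °C
Reagents that add atoms: none
Why: Stille coupling of the remaining α-bromo enoate under base-free conditions that spare the butenolide; the weakly bound AsPh3 ligand speeds up the transmetalation.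

Step 3
Reactants: 5 4-(but-3-en-1-yl)-3-ethenylfuran-2(5H)-one
Product: 6 4,5-dihydro-2-benzofuran-1(3H)-one (4,5-dihydrophthalide; diene C3a=C7a–C7=C6)
Conditions: second-generation Grubbs catalyst RuCl2(H2IMes)(PCy3)(=CHPh) (3 mol %), CH2Cl2 (0.01 M), 40 °C; product stored cold under argon
Reagents that add atoms: none
Why: Ring-closing olefin metathesis between the two terminal alkenes closes the six-membered ring with loss of ethene and places the new double bond at C6=C7 by construction; the tetrasubstituted, electron-poor C3a=C7a bond does not react with the ruthenium alkylidene.

Step 4
Reactants: 7 butanal; 8 nitromethane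
Product: 9 1-nitropentan-2-ol (racemic)
Conditions: KOt-Bu (5 mol %), THF/t-BuOH, 8 in excess, 0 °C to rt
Reagents that add atoms: none
Why: Henry (nitroaldol) addition; excess 8 and catalytic base limit double addition and aldehyde self-condensation, and the racemic carbinol centre is removed in step 5.

Step 5
Reactants: 9 1-nitropentan-2-ol
Product: 11 (E)-1-nitropent-1-ene, via 1-nitropentan-2-yl mesylate 10 (not isolated)
Conditions: MsCl, Et3N, CH2Cl2, −10 to 0 °C
Reagents that add atoms: none
Why: Mesylation and E1cB elimination through the nitronate give the conjugated nitroalkene as the thermodynamically preferred E isomer.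

Step 6
Reactants: 6 4,5-dihydro-2-benzofuran-1(3H)-one; 11 (E)-1-nitropent-1-ene
Product: 12 racemic Diels–Alder adduct, lactone-fused 2-nitro-3-propylbicyclo[2.2.2]oct-5-ene (C3'–NO2 on the carbon bonded to C3a and syn to the C7=C7a bridge, propyl on C8' bonded to C6 and anti to that bridge)
Conditions: 11 (3 equiv), toluene (2 M), BHT (2 mol %), 100 °C, sealed tube, argon
Reagents that add atoms: none
Why: Polar, asynchronous [4+2] cycloaddition with a nitroalkene as ketene equivalent: the electrophilic β-carbon of 11 should bond first to the unhindered terminus C6, which leaves allyl-cation character on C7 and the tertiary C3a with the lactone carbonyl at the nodal C7a, so the nitro carbon closes onto C3a; the E geometry fixes C3'/C8' trans, and an endo nitro group places the propyl group exo, which sets C3a, C6 and C8' in the relative sense needed.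

Step 7
Reactants: 12 racemic nitro adduct
Product: 14 racemic lactone-fused 3-propylbicyclo[2.2.2]oct-5-en-2-one (ketone C3' on C3a, propyl anti to the alkene bridge), via potassium nitronate 13 (not isolated)
Conditions: KOt-Bu (1.05 equiv), THF, −78 to 0 °C; then aqueous TiCl3 (4.5 equiv), NH4OAc buffer (pH 5–6), 0 °C to rt
Reagents that add atoms: water, O
Why: Reductive Nef reaction (McMurry type): C3'–H is the only acidic proton of 12, trivalent titanium reduces the nitronate to the imine, and hydrolysis in the weakly acidic buffer gives the ketone without enolising the epimerisable C8'.

Step 8
Reactants: 14 racemic bicyclooctenone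
Product: 15 (3aS,6R,8R)-8-propyl-4,5-dihydro-3H-3a,6-ethano-2-benzofuran-1,9(6H)-dione (bridge atoms 8 = C8' and 9 = C3'; single enantiomer)
Conditions: preparative SFC, amylose tris(3,5-dimethylphenylcarbamate) phase, CO2/i-PrOH
Reagents that add atoms: none
Why: Resolution by chromatography on a chiral stationary phase; no bond is made or broken, so C8' cannot epimerise, and every later intermediate is a single enantiomer.

Step 9
Reactants: 15 (3aS,6R,8R)-bicyclooctenone
Product: 16 (6S,7R,8'R) butenolide-fused endo-propyl cyclobutanone (4,5,6,7-tetrahydrophthalide with a cyclobutanone cis-fused at C6–C7; carbonyl C3' on C7, C8' on C6, propyl cis to ring B)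
Conditions: hν (300 nm lamps, Pyrex), degassed benzene (0.01 M), rt, stopped at partial conversion; recovered 15 resubmitted
Reagents that add atoms: none
Why: Excitation of the n–π* band of the β,γ-unsaturated ketone should cleave the allylic C3'–C3a bond (α-cleavage) to a singlet acyl–allyl radical pair whose allyl part spans C3a–C7a–C7. Recombination at C7 forms the C3'–C7 bond; the closest known reaction type is the photochemical 1,3-acyl shift of bicyclo[2.2.2]oct-5-en-2-ones to cis-bicyclo[4.2.0]octenones. Ring C closes by this 1,3-migration of the acyl terminus across the allyl unit (radical-pair recombination, formally a suprafacial [1,3] shift), not by a cycloaddition. The new stereocentre C7 is controlled by the tether: C3' stays bonded to C8' and through it to C6, so it can reach only the face of C7 on which C8' lies, which forces the cis ring fusion. C6 and C8' are not touched, and the propyl group that was anti to the alkene bridge in 15 ends up cis to ring B. The step needs the singlet 1,3-shift in preference to the triplet oxa-di-π-methane rearrangement and to decarbonylation; direct irradiation without a sensitiser and the presence of only one allylic α-bond (C3'–C3a) secure this. The double bond arrives at C3a=C7a, tetrasubstituted and conjugated with the lactone, so ring A appears in the same step. Because 16 is itself a β,γ-unsaturated cyclobutanone, a photostationary mixture is expected and the irradiation is stopped early.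

Step 10
Reactants: 16 endo-propyl cyclobutanone; 17 methyl 2-iodobenzoate
Product: 20 (6S,7R,8'R,3'R) spiro-phthalide butenolide (target skeleton with C3 still CH2), via aryl Grignard reagent 18 (not isolated), via magnesium alkoxide 19 (not isolated)
Conditions: 17, i-PrMgCl·LiCl, THF, −40 °C; then 16, LaCl3·2LiCl, THF, −78 to 0 °C; aqueous NH4Cl
Reagents that add atoms: none
Why: Iodine–magnesium exchange gives the ester-bearing aryl Grignard reagent, which adds to the strained cyclobutanone much faster than to the ring A lactone (the lanthanum salt favours 1,2-addition over enolisation), and the alkoxide closes ring D on the ortho ester; attack from the convex face, anti to ring B and to the endo propyl group, sets C3' with the aryl carbon convex and the lactone oxygen concave.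

Step 11
Reactants: 20 spiro-phthalide butenolide
Product: 21 2-(triisopropylsilyloxy)furan of 20 (furan from C1, O2, C3, C3a, C7a; silyloxy on C1)
Conditions: TIPSOTf, Et3N, CH2Cl2, 0 °C
Reagents that add atoms: triisopropylsilyl trifluoromethanesulfonate, CC(C)[Si](C(C)C)(C(C)C)OS(=O)(=O)C(F)(F)F
Why: Soft enolisation: O-silylation of the ring A carbonyl and loss of a C3 proton give the aromatic silyloxyfuran; C3 is preferred over C4 because only this deprotonation creates the furan, and ring D has no enolisable position.

Step 12
Reactants: 21 silyloxyfuran; 7 butanal
Product: 22 3-(1-hydroxybutyl) butenolide (mixture of epimers at C3 and at the carbinol carbon)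
Conditions: BF3·OEt2, CH2Cl2, −78 °C; aqueous NaHCO3
Reagents that add atoms: none
Why: Vinylogous Mukaiyama aldol addition; the silyloxyfuran reacts at its free 5-position (C3) because the α-position C7a is fully substituted, and the two new centres need no control since both are removed in step 13.

Step 13
Reactants: 22 3-(1-hydroxybutyl) butenolide
Product: 24 target, (Z)-3-butylidene spiro bis-lactone (6S,7R,8'R,3'R), via allylic mesylate 23 (not isolated)
Conditions: MsCl, Et3N, CH2Cl2, 0 °C; then DBU, 0 °C to rt, light excluded
Reagents that add atoms: none
Why: Mesylation and E1cB elimination through the C3-deprotonated 2-oxidofuran; the Z isomer, with the propyl chain turned towards O2, should be favoured because the E isomer suffers allylic strain against C4H2, as in the usual preparations of (Z)-3-alkylidene butenolides and phthalides.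

## Compound list

1 | 3,4-dibromofuran-2(5H)-one | O=C1OCC(Br)=C1Br | starting material
2 | but-3-en-1-ylboronic acid | OB(O)CCC=C | starting material
3 | 3-bromo-4-(but-3-en-1-yl)furan-2(5H)-one | O=C1OCC(CCC=C)=C1Br | intermediate
4 | tributyl(ethenyl)stannane | C=C[Sn](CCCC)(CCCC)CCCC | starting material
5 | 4-(but-3-en-1-yl)-3-ethenylfuran-2(5H)-one | O=C1OCC(CCC=C)=C1C=C | intermediate
6 | 4,5-dihydro-2-benzofuran-1(3H)-one | O=C1OCC2=C1C=CCC2 | intermediate
7 | butanal | CCCC=O | starting material
8 | nitromethane | C[N+](=O)[O-] | starting material
9 | 1-nitropentan-2-ol (racemic) | CCCC(O)C[N+](=O)[O-] | intermediate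
10 | 1-nitropentan-2-yl methanesulfonate (racemic) | CCCC(OS(C)(=O)=O)C[N+](=O)[O-] | intermediate (not isolated)
11 | (E)-1-nitropent-1-ene | CCC/C=C/[N+](=O)[O-] | intermediate
12 | racemic nitro Diels–Alder adduct (nitro syn, propyl anti to the C7=C7a bridge) | O=C1OC[C@]23CC[C@H](C=C12)[C@@H](CCC)[C@@H]3[N+](=O)[O-] | intermediate
13 | potassium nitronate of 12 (racemic) | O=C1OC[C@]23CC[C@H](C=C12)[C@@H](CCC)C3=[N+]([O-])[O-].[K+] | intermediate (not isolated)
14 | racemic 8-propyl-4,5-dihydro-3H-3a,6-ethano-2-benzofuran-1,9(6H)-dione | O=C1OC[C@]23CC[C@H](C=C12)[C@@H](CCC)C3=O | intermediate
15 | (3aS,6R,8R)-8-propyl-4,5-dihydro-3H-3a,6-ethano-2-benzofuran-1,9(6H)-dione | O=C1OC[C@]23CC[C@H](C=C12)[C@@H](CCC)C3=O | intermediate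
16 | (6S,7R,8'R) butenolide-fused endo-propyl cyclobutanone | C1OC(=O)C2=C1CC[C@H]1[C@@H](CCC)C(=O)[C@@H]21 | intermediate
17 | methyl 2-iodobenzoate | COC(=O)c1ccccc1I | starting material
18 | 2-(methoxycarbonyl)phenylmagnesium chloride (LiCl complex) | COC(=O)c1ccccc1[Mg]Cl | intermediate (not isolated)
19 | chloromagnesium alkoxide of the C3' tertiary alcohol (C3' R) | C1OC(=O)C2=C1CC[C@H]1[C@@H](CCC)[C@](O[Mg]Cl)(c3ccccc3C(=O)OC)[C@@H]21 | intermediate (not isolated)
20 | (6S,7R,8'R,3'R) spiro-phthalide butenolide | C1OC(=O)C2=C1CC[C@H]1[C@@H](CCC)[C@@]3(OC(=O)c4ccccc43)[C@@H]21 | intermediate
21 | 2-(triisopropylsilyloxy)furan of 20 | CC(C)[Si](C(C)C)(C(C)C)Oc1occ2CC[C@H]3[C@@H](CCC)[C@@]4(OC(=O)c5ccccc54)[C@H]3c12 | intermediate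
22 | 3-(1-hydroxybutyl) butenolide (epimers at C3 and carbinol) | CCCC(O)C1OC(=O)C2=C1CC[C@H]1[C@@H](CCC)[C@@]3(OC(=O)c4ccccc43)[C@@H]21 | intermediate
23 | mesylate of 22 | CCCC(OS(C)(=O)=O)C1OC(=O)C2=C1CC[C@H]1[C@@H](CCC)[C@@]3(OC(=O)c4ccccc43)[C@@H]21 | intermediate (not isolated)
24 | target, (Z)-3-butylidene spiro bis-lactone (6S,7R,8'R,3'R) | CCC/C=C1\OC(=O)C2=C1CC[C@H]1[C@@H](CCC)[C@@]3(OC(=O)c4ccccc43)[C@@H]21 | target

## Step count and least certain steps

Total: 13 steps. Longest linear sequence: 11 steps (1, 2, 3, 6, 7, 8, 9, 10, 11, 12, 13).

**Step 6 (Diels–Alder).**
- Risk: a slow cycloaddition on a trisubstituted, acyl-bearing diene, so that dimerisation or aromatisation of 6 competes. Incomplete endo selectivity of the nitro group would put part of the material into the wrong propyl series. The regiochemistry rests on a polarity argument.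
- Fallback, from 6 back to 15: 6 is combined with (E)-hex-2-enal under iminium catalysis by a chiral 5-benzyl-2,2,3-trimethylimidazolidin-4-one salt. This dienophile is more electrophilic at room temperature and should give the endo aldehyde adduct F1 enantioselectively. TIPSOTf and Et3N convert it into the silyl enol ether F2. Ozonolysis of that electron-rich double bond (O3, CH2Cl2, −78 °C, then Me2S) removes the formyl carbon and gives 15, so steps 7 and 8 are bypassed.

**Step 9 (key step).**
- Risk: an unfavourable photostationary mixture and secondary photolysis of the cyclobutanone (reverse shift, loss of ketene, decarbonylation), because the product still carries a β,γ-unsaturated ketone chromophore. Leakage into the triplet oxa-di-π-methane path is also possible.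
- Fallback, from 6 back to 20: ring C is made by an intermolecular [2+2] photocycloaddition. 6 and commercial (Z)-3-butylidenephthalide are irradiated with a triplet sensitiser such as thioxanthone; the diene terminus C6 should bond to the alkene CH and C7 to the oxygen-bearing carbon. The head-to-head, cis-fused, endo-propyl isomer is separated and resolved on a chiral phase to give 20. No new compound is made on this way (F0); it costs selectivity and a late resolution.

**Step 7 (Nef reaction).**
- Risk: slow nitronate formation at the hindered C3' next to the quaternary C3a, base-induced opening of or conjugate addition to the unsaturated lactone, and epimerisation of C8' once the ketone is present.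
- Fallback, from 12 back to 14: the nitro group is reduced without a strong base to the oxime F3 (SnCl2·2H2O, PhSH, Et3N), and the oxime is cleaved with buffered aqueous TiCl3.
- If the C8' epimer accumulates, it can be returned by deprotonation with LiN(SiMe3)2 and kinetic protonation from the alkene face.

**Step 10 (aryl addition and lactonisation).**
- Risk: deprotonation at C3 (γ to the butenolide) or at C8' in place of addition, and attack on the ring A lactone.
- Fallback, from 16 back to 20: the three-component aryne coupling. The aryne precursor A5 with CsF in MeCN, the isocyanide A6 and 16 should give the N-tert-butyl iminolactone F4 by convex-face attack under neutral conditions. Mild aqueous acid hydrolyses the imidate to 20.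

**Step 13 (elimination).**
- Risk: formation of the E isomer, or base-induced migration of the C3a=C7a double bond in the dienyl lactone.
- Fallback, from 21 back to 24: an olefination replaces the elimination. 21 is brominated at C3 (NBS, THF, −78 °C) to the γ-bromo butenolide F5. Michaelis–Arbuzov reaction with P(OMe)3 gives the γ-phosphonate F6. Horner–Wadsworth–Emmons reaction with 7 (LiN(SiMe3)2, THF, −78 °C) gives 24.

## Further compounds

F1 | step 6 | endo aldehyde Diels–Alder adduct (CHO on C3', syn to the C7=C7a bridge; propyl anti) | O=C1OC[C@]23CC[C@H](C=C12)[C@@H](CCC)[C@@H]3C=O
F2 | step 6 | triisopropylsilyl enol ether of F1 | O=C1OC[C@]23CC[C@H](C=C12)[C@@H](CCC)C3=CO[Si](C(C)C)(C(C)C)C(C)C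
F0 | step 9 | none | none
F3 | step 7 | C3' oxime of 14 | O=C1OC[C@]23CC[C@H](C=C12)[C@@H](CCC)C3=NO
F4 | step 10 | spiro N-tert-butyl iminolactone of 20 | C1OC(=O)C2=C1CC[C@H]1[C@@H](CCC)[C@@]3(OC(=NC(C)(C)C)c4ccccc43)[C@@H]21
F5 | step 13 | 3-bromo butenolide (C3 epimers) | BrC1OC(=O)C2=C1CC[C@H]1[C@@H](CCC)[C@@]3(OC(=O)c4ccccc43)[C@@H]21
F6 | step 13 | dimethyl C3-phosphonate (C3 epimers) | COP(=O)(OC)C1OC(=O)C2=C1CC[C@H]1[C@@H](CCC)[C@@]3(OC(=O)c4ccccc43)[C@@H]21
A1 | alternative 1 | cyclobut-2-enone | O=C1C=CC1
A2 | alternative 1 | (E)-1-(tert-butyldimethylsilyloxy)buta-1,3-diene | C=C/C=C/O[Si](C)(C)C(C)(C)C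
A3 | alternative 1 | endo silyloxy cis-bicyclo[4.2.0]octenone | O=C1C[C@@H]2CC=C[C@H](O[Si](C)(C)C(C)(C)C)[C@H]12
A4 | alternative 2 | endo-8-propylbicyclo[4.2.0]oct-2-en-7-one | C1C=C[C@H]2[C@@H](CCC)C(=O)[C@H]2C1
A5 | alternative 2 | 2-(trimethylsilyl)phenyl trifluoromethanesulfonate | C[Si](C)(C)c1ccccc1OS(=O)(=O)C(F)(F)F
A6 | alternative 2 | tert-butyl isocyanide | CC(C)(C)[N+]#[C-]
A7 | alternative 2 | spiro N-tert-butyl iminoisobenzofuran on the propyl bicyclo[4.2.0]octene | C1C=C[C@H]2[C@@H](CCC)[C@@]3(OC(=NC(C)(C)C)c4ccccc43)[C@H]2C1
A8 | alternative 3 | enyne precursor of the tetraene | CCC/C=C/C#CC1=C(/C=C2\OC(=O)c3ccccc23)C(=O)OC1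
A9 | alternative 3 | (E,Z,Z,Z)-tetraene | CCC/C=C/C=C\C1=C(/C=C2\OC(=O)c3ccccc23)C(=O)OC1
A10 | alternative 3 | 4,5-didehydro spiro-phthalide tetracycle | C1OC(=O)C2=C1C=C[C@H]1[C@@H](CCC)[C@@]3(OC(=O)c4ccccc43)[C@@H]21
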